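A pitfall with a flask like this is to treat the weak free base as the lever on conversion, when the charge of nucleophile and one ratio of rate constants may set the limit.

    electrophile + nucleophile → acid set free + target (k1 = 0.0955 M⁻¹ s⁻¹)
    nucleophile + acid set free ⇌ protonated nucleophile, settled at all times (K2 = 1.20 × 10⁵ M⁻¹)
    acid set free + free base ⇌ salt of the base (K3 = 57.3 M⁻¹, k3 = 1.66 M⁻¹ s⁻¹)
    acid set free + free base ⇌ idle adduct, settled at all times (K4 = 98 M⁻¹)
    acid set free + scavenger → scavenged by-product (k5 = 0.416 M⁻¹ s⁻¹)
    nucleophile + target → over-reaction product (k6 = 0.305 M⁻¹ s⁻¹)

- epsilon: electrophile 20 mM; nucleophile 1.00 equiv; free base 1.10 equiv; scavenger 1.50 equiv; time 4.0 h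
- eta: electrophile 20 mM; nucleophile 1.00 equiv; free base 1.70 equiv; scavenger 1.50 equiv; time 4.0 h

* part of the electrophile that has reacted at the end, epsilon
* part of the electrophile that has reacted at the end, eta
* what raising the equivalents of free base from its lowest to its highest value here does to the part of the electrophile that has reacted (changes below 5 percentage points count as none) (it falls / it rises / no change)

- acid set free is meant together with its idle adduct
- run time (epsilon): 4.0 h

I began with the two steps that use nucleophile, target-making and over-reaction. Both rates carry free nucleophile as a factor, so dividing one by the other removed both it and time. That left the selectivity factor κ = 3.19, the over-reaction rate constant divided by the target-making one. With x the electrophile left and p the target, both as fractions of the electrophile charged, I integrated: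

dp/dx = −1 + κp/x, so p = (x − x^κ)/(κ − 1)

Each electrophile lost takes one nucleophile, and each over-reaction takes another. One equivalent, spent completely, therefore gives:

x = (1 − p)/2

I solved this by passes, starting from x = 0.5:

p = 0.178, x = 0.411

p = 0.161, x = 0.420

So the ceiling was 58.0% reacted.

My first doubt was that acid locks up nucleophile as its protonated form. But free nucleophile had cancelled, so locking changes the clock and leaves the curve alone. The locked nucleophile must still be released, which needs 11.6 mM of acid removed, and the scavenger charge of 30.0 mM is larger.

My second doubt was the base. Free base stands in neither rate of the curve, so acid held by it could change the clock but not the curve. I therefore expected no change.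

My third doubt, the four hours, I could not close by hand, so I committed only to a value somewhat under the ceiling in both flasks.

The forecast gave 57% for epsilon, 57.5% for eta and no change, with the nucleophile's hold on the acid “making extra base nearly irrelevant”.

The simulation gave 57.0% for epsilon and 57.0% for eta, so the trend was no change, a shift of 0.0071 percentage points. In eta, target-making had half its turnover behind it by 0.0826 h and over-reaction by 0.245 h, while the scavenger step reached that mark at 1.45 h, with 2.64 mM protonated nucleophile still standing at 2.00 h. Eta's 43.0% electrophile at 4.00 h put into the curve gives 16.5% target, and the flask held 16.5%. The neighbour flask, eta with 2.50 equiv nucleophile, kept 2.76% electrophile, for which the curve gives 1.26% target, and it held 1.26%.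

The constants used here are invented; what happens was integrated by code.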